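The numbers in the tables were computed for an exercise.

South-west carries more Z than west, 1.5 equiv against 1 equiv, yet by 2.50 min it has lost 4.10% of its X to something other than D, and west 4.20%. I call k_L the leak constant: the X missing from X + D, per minute and per X present, taking the mean of start and reading as the X present. It reads 0.0200 min⁻¹ in west and 0.0209 min⁻¹ in south-west, so I read the leak as indifferent to Z, and I take it as first order in X. South, at −14 °C, reads 0.108 min⁻¹, and interpolating ln k_L in temperature gives 0.0429 min⁻¹ at −20 °C.

| flask | X | Z | temperature | remark | time |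
|---|---|---|---|---|---|
| west | 0.25 M | 1 equiv | −25 °C | run made earlier |  |
| south | 0.25 M | 0.67 equiv | −14 °C | run made earlier |  |
| south-west | 0.25 M | 1.5 equiv | −25 °C | run made earlier |  |
| theta | 0.25 M | 1.00 equiv | −20 °C | everything together at the start | 20 min |
| zeta | 0.25 M | 1.00 equiv (fed, over 15 min) |  | the addition at −60 °C, then warmed to −20 °C; the feed brings no volume worth counting | 20 min |
| alpha | 0.25 M | 1.00 equiv (fed, over 15 min) | −20 °C | all else is in the flask from the start; the feed brings no volume worth counting | 20 min |
| epsilon | 0.25 M (fed, over 15 min) | 1.00 equiv | −20 °C | all else is in the flask from the start; the feed brings no volume worth counting | 20 min |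

- west (time / min: D / %, X / %): 0.833: 12.7, 86.2; 2.50: 27.4, 68.4; 4.00: 34.9, 58.3; 6.00: 40.4, 50.9; 10.0: 42.7, 43.0; 12.0: 42.2, 41.0
- south (time / min: D / %, X / %): 2.00: 20.9, 61.7; 4.00: 17.1, 51.3; 6.00: 12.4, 46.0; 8.00: 7.6, 40.2; 10.0: 4.3, 34.9; 12.0: 2.2, 32.7
- south-west (time / min: D / %, X / %): 1.00: 21.0, 76.9; 1.50: 28.8, 69.6; 2.50: 38.8, 57.1; 4.00: 47.4, 45.4; 8.00: 56.8, 33.4; 12.0: 56.9, 29.0

(readings scatter by 0.3 percentage points)



* which flask leads in amount of D, in percent of the X charged ("all alike" within 1.5 percentage points) (theta / zeta / alpha / epsilon / all alike)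
* how much D is there at the end, in percent of the X charged: theta
* how much D is there at the end, in percent of the X charged: zeta
* how much D is there at the end, in percent of the X charged: alpha
* how much D is there at the end, in percent of the X charged: epsilon

My measure is the leak number Λ, k_L times the feed time, a Damköhler number: 0.644. Now the settings, by hand. Feed Z into X at −20 °C, as alpha does: integrating dX/dt = −k_L X over the feed gives 1 − exp(−Λ), an estimate of 47.5% of the X leaked by the end of the feed, if X took no other path. Cool the feed, as zeta does: extrapolated to −60 °C, Λ is 0.001404, far smaller, and the last 5.00 min, spent warm, add an estimated 19.3%. Feed X into Z, as epsilon does: the mean X during the feed is at most half the charge, so with Λ/2 in the same formula my estimate is 27.5%. Zeta's estimate is the lowest, so I put zeta first, then epsilon, with alpha behind.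

The forecast differs: alpha leads, with theta 21%, zeta 36%, alpha 38% and epsilon 25%, on the ground that “Alpha's slow feed spares Z”.

The flasks give theta 22.5%, zeta 37.4%, alpha 17.3% and epsilon 30.6%, so zeta leads.

    X + Z ⇌ D (K = 7.40 M⁻¹, k = 1.20 M⁻¹ min⁻¹, Ea = 52.0 kJ mol⁻¹, ΔH = −35.0 kJ mol⁻¹)
    X + Z → J, rate k2*[X] as long as [Z] is above zero (k = 0.0450 min⁻¹, Ea = 83.0 kJ mol⁻¹)
    D ⇌ G (K = 1.70, k = 0.0120 min⁻¹, Ea = 69.0 kJ mol⁻¹, ΔH = −56.0 kJ mol⁻¹)
    (constants at −20 °C)

In the scheme the leak appears as the step to J. In alpha, J stands at 44.3% at 15.0 min, against my estimate of 47.5%. In epsilon, k_L times the time integral of the simulated X gives 15.5% by the end of the feed, and J stands at 17.2%. Alpha is not at rest at 20.0 min: it still holds X 28.7%, beside J 51.5%. At 200 min, alpha's J reaches 97.2%, zeta's D has fallen to 0.203%, and alpha's D to 0.0973%.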